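**Retrosynthetic overview**
1. Botcinin J ⇒ Z-selective Still–Gennari olefination (C2'=C3') of a core-bound phosphonoacetate with 2-oxooctanal. The C7 ester and the C3 acetate come from site-selective double acylation of the bicyclic diol.
2. Bicyclic diol ⇒ one flask from a fully acyclic C1–C9 (4E)-enoyl imide. A C3–OH-directed epoxidation is followed by acid: O8 opens the oxirane at C4 (6-endo, inversion), and the freed C5–OH lactonises on C1 and expels the auxiliary.
3. Ring order inside that operation: transient oxirane → ring A (tetrahydropyran, O8–C4) → ring B (δ-lactone, O5–C1). C4 and C5 are set there.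
4. Acyclic imide ⇒ anti-aldol (C2–C3) of an N-propionyl oxazolidinone with an (E)-enal. The enal ⇒ cross-metathesis (C4=C5) with methacrolein.
5. Homoallylic alcohol ⇒ (Z)-crotylboration (C6–C7) of O-silyl (S)-lactaldehyde made from ethyl (S)-lactate (C8).

Assumption: the SMILES is taken literally, so the side chain is the (Z)-4-oxodec-2-enoate. The core is (2R,3S,4S,5S,6R,7R,8S) in botcinin numbering, which is used throughout: C1 is the lactone C=O, C4/C5 are the ring-fusion carbons, and C9 is the methyl on C8. Compounds 10 and 17 and (+)-Ipc2BOMe are bought as catalogue reagents.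

**Step 1**
Reactants: 1 ethyl (S)-lactate
Product: 2 ethyl (2S)-2-(triethylsilyloxy)propanoate
Conditions: TESCl, imidazole, CH2Cl2, 0 °C to rt
Reagents that add atoms: chlorotriethylsilane (TESCl), CC[Si](Cl)(CC)CC
Why: Imidazole-promoted silyl ether formation leaves the lactate stereocentre (future C8) untouched, and TES is chosen because it outlasts the TMS removal of step 5 yet falls off under the acid of step 6.

**Step 2**
Reactants: 2 ethyl (2S)-2-(triethylsilyloxy)propanoate
Product: 3 (2S)-2-(triethylsilyloxy)propanal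
Conditions: i-Bu2AlH (1.05 equiv), CH2Cl2, −78 °C; aq. Rochelle salt; used at once
Reagents that add atoms: none
Why: Partial ester reduction stops at the aluminium hemiacetal at −78 °C and releases the aldehyde only on work-up, so the α-stereocentre is not epimerised.

**Step 3**
Reactants: 3 (2S)-2-(triethylsilyloxy)propanal; 4 cis-2-butene
Product: 7 (2S,3R,4S)-4-methyl-2-(triethylsilyloxy)hex-5-en-3-ol, via (Z)-crotyldiisopinocampheylborane 5 (not isolated), via borinate ester 6 (not isolated)
Conditions: 4 (excess), KOt-Bu, n-BuLi, THF, −78 to −45 °C; (+)-Ipc2BOMe [from (−)-α-pinene], −78 °C; BF3·OEt2; 3, −78 °C, 4 h; then 3 M NaOH, 30% H2O2, 0 °C to rt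
Reagents that add atoms: none
Why: Brown asymmetric crotylboration runs through a closed Zimmerman–Traxler chair, so the Z-crotyl geometry gives the 6,7-syn relation, and the Ipc ligands select the aldehyde face that is also the Felkin–Anh face (matched pair), which gives 7R and the 7,8-anti diol pattern.

**Step 4**
Reactants: 7 (2S,3R,4S)-4-methyl-2-(triethylsilyloxy)hex-5-en-3-ol; 8 methacrolein
Product: 9 (2E,4S,5R,6S)-5-hydroxy-2,4-dimethyl-6-(triethylsilyloxy)hept-2-enal
Conditions: 8 (8 equiv), second-generation Hoveyda–Grubbs catalyst (5 mol %), CH2Cl2, 40 °C, 16 h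
Reagents that add atoms: none
Why: Olefin cross-metathesis of a terminal alkene with excess electron-poor 1,1-disubstituted methacrolein gives the cross product selectively as the E-trisubstituted enal, and no stereocentre is touched.

**Step 5**
Reactants: 9 (2E,4S,5R,6S)-5-hydroxy-2,4-dimethyl-6-(triethylsilyloxy)hept-2-enal; 10 (4S)-4-benzyl-3-propanoyl-1,3-oxazolidin-2-one
Product: 12 (4S)-4-benzyl-3-[(2R,3S,4E,6S,7R,8S)-3,7-dihydroxy-2,4,6-trimethyl-8-(triethylsilyloxy)non-4-enoyl]-1,3-oxazolidin-2-one, via bis-TMS aldol adduct 11 (not isolated)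
Conditions: 10 (1.3 equiv), MgCl2 (20 mol %), Et3N (4 equiv), TMSCl (3 equiv), EtOAc, rt, 24 h; then PPTS (cat.), MeOH, 0 °C, 20 min
Reagents that add atoms: none
Why: In the Evans magnesium-halide-catalysed anti-aldol (soft enolisation, TMSCl turnover) the chelated Z-enolate is attacked on the face away from the benzyl group (sets 2R) with anti topology on the non-α-enolisable enal (sets 3S), while the C7–OH is masked in the flask as its TMS ether.

**Step 6 (key step)**
Reactants: 12 (4S)-4-benzyl-3-[(2R,3S,4E,6S,7R,8S)-3,7-dihydroxy-2,4,6-trimethyl-8-(triethylsilyloxy)non-4-enoyl]-1,3-oxazolidin-2-one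
Product: 16 (3R,4S,4aR,6S,7R,8R,8aS)-4,7-dihydroxy-3,4a,6,8-tetramethylhexahydropyrano[3,2-b]pyran-2(3H)-one (bicyclic core diol), via TES epoxy alcohol 13 (not isolated), via epoxy triol 14 (not isolated), via tetrahydropyran imide 15 (not isolated)
Conditions: VO(acac)2 (3 mol %), t-BuOOH (1.3 equiv, decane), CH2Cl2, 0 °C, 3 h; then same flask: (CF3)2CHOH, H2O (5 equiv), CSA (0.3 equiv), 0 °C to rt, 12 h
Reagents that add atoms: tert-butyl hydroperoxide, CC(C)(C)OO
Why: Proposed new method: this is a telescoped directed-epoxidation / epoxide-opening / acyl-transfer cascade in which (a) the C3 vanadate ester delivers oxygen through the A(1,2)-minimised erythro transition state to the alkene face that the A(1,3)-locked C6 centre also leaves open (anti to the C7–C9 chain), which fixes C5; (b) acid in the ionising, non-nucleophilic fluoroalcohol removes the TES group, and O8, held on the opposite face, attacks the tertiary, methyl-stabilised C4 from the rear in an all-equatorial chair (6-endo-tet, inversion sets C4, ring A); and (c) the liberated equatorial C5–OH acylates itself on the imide and expels the oxazolidinone (trans-fused ring B), the closest known reaction types being VO(acac)2/t-BuOOH epoxidation of 2-methyl allylic alcohols, methyl-directed endo-selective epoxy-alcohol cyclisation of polyether synthesis, and lactonisation of δ-hydroxy N-acyloxazolidinones.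

**Step 7**
Reactants: 16 bicyclic core diol; 17 bis(2,2,2-trifluoroethyl)phosphonoacetic acid
Product: 19 (3R,4S,4aS,6S,7R,8R,8aS)-4-acetoxy-3,4a,6,8-tetramethyl-2-oxooctahydropyrano[3,2-b]pyran-7-yl bis(2,2,2-trifluoroethyl)phosphonoacetate, via C7 mono-phosphonoacetate 18 (not isolated)
Conditions: 17 (1.1 equiv), DCC, DMAP (5 mol %), CH2Cl2, −10 °C, 4 h; then same flask: Ac2O (5 equiv), pyridine, DMAP (0.5 equiv), rt, 18 h
Reagents that add atoms: acetic anhydride, CC(=O)OC(C)=O
Why: Steglich esterification takes the equatorial C7–OH first because the C3–OH is neopentyl-like (next to quaternary C4 and cis to two methyls), and forced DMAP acetylation then caps C3 with retention at all centres.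

**Step 8**
Reactants: 20 octane-1,2-diol
Product: 21 2-oxooctanal
Conditions: (COCl)2 (3 equiv), DMSO (6 equiv), CH2Cl2, −78 °C; Et3N (10 equiv), −78 to 0 °C; pentane, filtration, short-path distillation, used at once
Reagents that add atoms: none
Why: Double Swern oxidation converts both carbinols of a terminal 1,2-diol to the α-keto aldehyde without C–C cleavage and delivers it anhydrous.

**Step 9**
Reactants: 19 core phosphonoacetate acetate; 21 2-oxooctanal
Product: 22 botcinin J, (3R,4S,4aS,6S,7R,8R,8aS)-4-acetoxy-3,4a,6,8-tetramethyl-2-oxooctahydropyrano[3,2-b]pyran-7-yl (2Z)-4-oxodec-2-enoate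
Conditions: KN(SiMe3)2 (1.0 equiv), 18-crown-6 (5 equiv), THF, −78 °C, 20 min; 21 (1.5 equiv), −78 °C, 1 h; AcOH quench at −78 °C; neutral silica, no amines, dark
Reagents that add atoms: none
Why: In the Still–Gennari variant of the Horner–Wadsworth–Emmons reaction the electron-poor phosphonate collapses irreversibly from the kinetic syn adduct to the Z-enoate, the aldehyde of 21 reacts far faster than its ketone, and one equivalent of base is consumed by the very acidic P–CH2–C=O site, so C2 and the β-acetoxy lactone are spared.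

**Compound list**
1 | ethyl (S)-lactate | C[C@H](O)C(=O)OCC | starting material
2 | ethyl (2S)-2-(triethylsilyloxy)propanoate | C[C@H](O[Si](CC)(CC)CC)C(=O)OCC | intermediate
3 | (2S)-2-(triethylsilyloxy)propanal | C[C@H](O[Si](CC)(CC)CC)C=O | intermediate
4 | cis-2-butene | C/C=C\C | starting material
5 | (Z)-crotyldiisopinocampheylborane (Ipc from (−)-α-pinene) | C/C=C\CB([C@H]1C[C@H]2C[C@@H]([C@@H]1C)C2(C)C)[C@H]1C[C@H]2C[C@@H]([C@@H]1C)C2(C)C | intermediate
6 | borinate ester (diisopinocampheylborinate of 7) | C[C@H](O[Si](CC)(CC)CC)[C@H](OB([C@H]1C[C@H]2C[C@@H]([C@@H]1C)C2(C)C)[C@H]1C[C@H]2C[C@@H]([C@@H]1C)C2(C)C)[C@@H](C)C=C | intermediate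
7 | (2S,3R,4S)-4-methyl-2-(triethylsilyloxy)hex-5-en-3-ol | C[C@H](O[Si](CC)(CC)CC)[C@H](O)[C@@H](C)C=C | intermediate
8 | methacrolein | C=C(C)C=O | starting material
9 | (2E,4S,5R,6S)-5-hydroxy-2,4-dimethyl-6-(triethylsilyloxy)hept-2-enal | C[C@H](O[Si](CC)(CC)CC)[C@H](O)[C@@H](C)/C=C(\C)C=O | intermediate
10 | (4S)-4-benzyl-3-propanoyl-1,3-oxazolidin-2-one | CCC(=O)N1[C@@H](Cc2ccccc2)COC1=O | starting material
11 | bis-TMS aldol adduct (3,7-bis-O-TMS ether of 12) | C[C@H](O[Si](CC)(CC)CC)[C@H](O[Si](C)(C)C)[C@@H](C)/C=C(\C)[C@@H](O[Si](C)(C)C)[C@@H](C)C(=O)N1[C@@H](Cc2ccccc2)COC1=O | intermediate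
12 | (4S)-4-benzyl-3-[(2R,3S,4E,6S,7R,8S)-3,7-dihydroxy-2,4,6-trimethyl-8-(triethylsilyloxy)non-4-enoyl]-1,3-oxazolidin-2-one | C[C@H](O[Si](CC)(CC)CC)[C@H](O)[C@@H](C)/C=C(\C)[C@@H](O)[C@@H](C)C(=O)N1[C@@H](Cc2ccccc2)COC1=O | intermediate
13 | TES epoxy alcohol, the (4S,5S)-epoxide of 12 (erythro to C3–OH, oxirane O anti to the C7–C9 chain) | C[C@H](O[Si](CC)(CC)CC)[C@H](O)[C@@H](C)[C@@H]1O[C@@]1(C)[C@@H](O)[C@@H](C)C(=O)N2[C@@H](Cc3ccccc3)COC2=O | intermediate
14 | epoxy triol (13 without TES) | C[C@H](O)[C@H](O)[C@@H](C)[C@@H]1O[C@@]1(C)[C@@H](O)[C@@H](C)C(=O)N2[C@@H](Cc3ccccc3)COC2=O | intermediate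
15 | tetrahydropyran imide, (4S)-4-benzyl-3-{(2R,3S)-3-[(2S,3S,4R,5R,6S)-3,5-dihydroxy-2,4,6-trimethyloxan-2-yl]-3-hydroxy-2-methylpropanoyl}-1,3-oxazolidin-2-one | O[C@@H]1[C@@H](C)[C@H](O)[C@](C)(O[C@H]1C)[C@@H](O)[C@@H](C)C(=O)N2[C@@H](Cc3ccccc3)COC2=O | intermediate
16 | bicyclic core diol, (3R,4S,4aR,6S,7R,8R,8aS)-4,7-dihydroxy-3,4a,6,8-tetramethylhexahydropyrano[3,2-b]pyran-2(3H)-one | O[C@@H]1[C@@H](C)[C@@H]2OC(=O)[C@H](C)[C@H](O)[C@@]2(C)O[C@H]1C | intermediate
17 | bis(2,2,2-trifluoroethyl)phosphonoacetic acid | OC(=O)CP(=O)(OCC(F)(F)F)OCC(F)(F)F | starting material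
18 | C7 mono-phosphonoacetate of 16 (C3–OH free) | O=C(CP(=O)(OCC(F)(F)F)OCC(F)(F)F)O[C@@H]1[C@@H](C)[C@@H]2OC(=O)[C@H](C)[C@H](O)[C@@]2(C)O[C@H]1C | intermediate
19 | 3-O-acetyl-7-O-[bis(2,2,2-trifluoroethyl)phosphonoacetyl] core | O=C(CP(=O)(OCC(F)(F)F)OCC(F)(F)F)O[C@@H]1[C@@H](C)[C@@H]2OC(=O)[C@H](C)[C@H](OC(C)=O)[C@@]2(C)O[C@H]1C | intermediate
20 | octane-1,2-diol (racemic) | CCCCCCC(O)CO | starting material
21 | 2-oxooctanal | CCCCCCC(=O)C=O | intermediate
22 | botcinin J | CCCCCCC(=O)/C=C\C(=O)O[C@@H]1[C@@H](C)[C@@H]2OC(=O)[C@H](C)[C@H](OC(C)=O)[C@@]2(C)O[C@H]1C | target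

**Step count**
Total step count: 9. Longest linear sequence: 8 (steps 1–7 and 9, from 1).

**Three steps most likely to fail**

**Step 6.** The C3 oxygen withdraws electron density from C4. Three side reactions can therefore compete with the 6-endo closure:
- 5-exo attack of O8 at C5, giving a tetrahydrofuran and then a γ-lactone through the C4–OH.
- 5-endo attack of the free C7–OH at C4.
- A semipinacol hydride shift from C3.

In addition, the homoallylic C7–OH could misdirect part of the epoxidation.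

Fallback (sets out from 9, comes back at 15): the rings are closed one at a time, and C4 is made allylic as well as tertiary before ring A is closed. Wittig methylenation of 9 (Ph3P=CH2, THF, 0 °C) gives the diene (2S,3R,4S,5E)-4,6-dimethyl-2-(triethylsilyloxy)octa-5,7-dien-3-ol F1. Epoxidation of only the trisubstituted, more electron-rich alkene uses the L-sorbose-derived enantiomer of the Shi ketone and KHSO5 (reagent control, reinforced by A(1,3) strain at C6). It gives the TES vinyl oxirane (2S,3R,4R)-4-[(2S,3S)-3-ethenyl-3-methyloxiran-2-yl]-2-(triethylsilyloxy)pentan-3-ol F2. CSA in wet CH2Cl2 removes the silyl group to give the vinyl oxirane diol F3. This closes by π-activated 6-endo opening to the vinyl tetrahydropyran (2R,3S,4R,5R,6S)-2-ethenyl-2,4,6-trimethyloxane-3,5-diol F4. Ozonolysis (O3, then Me2S) gives (2S,3S,4R,5R,6S)-3,5-dihydroxy-2,4,6-trimethyloxane-2-carbaldehyde F5. The MgCl2/Et3N/TMSCl anti-aldol with 10 (F5 cannot enolise, and its hydroxyls are silylated in the flask) gives the tris-TMS ether of 15 F6. Methanolysis with PPTS returns 15, which CSA lactonises to 16.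

**Step 9.** The α-keto aldehyde oligomerises and hydrates easily, the Z:E ratio on such an electrophile is untested, and the Z-enedicarbonyl product isomerises with any nucleophile or base.

Fallback (sets out from 16, comes back at 22): the Z geometry is taken from syn-hydrogenation of an alkyne instead of from an olefination. Propiolic acid dianion (2 equiv LiN(i-Pr)2, THF, −78 °C) adds to heptanal to give 4-hydroxydec-2-ynoic acid F7. CrO3/H2SO4 in acetone then gives 4-oxodec-2-ynoic acid F8. DCC coupling without a nucleophilic amine catalyst acylates the C7–OH of 16 to give the 7-O-(4-oxodec-2-ynoyl) ester F9. Ac2O with Sc(OTf)3 (no amine, which would add to the ynone) gives the 3-O-acetyl-7-O-(4-oxodec-2-ynoyl) core F10. Hydrogenation with H2 over Pd/CaCO3 poisoned by Pb(OAc)2 and quinoline, stopped at one equivalent, gives 22.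

**Step 5.** Enal 9 carries a γ-hydrogen at the C6 stereocentre and a free hydroxyl. Et3N/TMSCl may convert part of it into a silyl dienol ether (loss of C6 integrity), and a β-alkyl enal is at the edge of the aldehyde range known for this aldol.

Fallback (sets out from 7, 8 and 10, comes back at 12; step 4 falls away): the order of the two C–C bond formations is swapped. The same magnesium-catalysed anti-aldol is run on methacrolein 8 itself, a small aldehyde with no γ-hydrogen. It gives the O-TMS ether of the methacrolein adduct F11 and, after PPTS/MeOH, (4S)-4-benzyl-3-[(2R,3S)-3-hydroxy-2,4-dimethylpent-4-enoyl]-1,3-oxazolidin-2-one F12. Cross-metathesis of F12 (3 equiv, excess recovered) with 7 then gives 12 directly (second-generation Hoveyda–Grubbs catalyst, 10 mol %, toluene, 60 °C, ethene purged).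

**Further compounds**
F1 | step 6 | (2S,3R,4S,5E)-4,6-dimethyl-2-(triethylsilyloxy)octa-5,7-dien-3-ol | C[C@H](O[Si](CC)(CC)CC)[C@H](O)[C@@H](C)/C=C(\C)C=C
F2 | step 6 | (2S,3R,4R)-4-[(2S,3S)-3-ethenyl-3-methyloxiran-2-yl]-2-(triethylsilyloxy)pentan-3-ol | C[C@H](O[Si](CC)(CC)CC)[C@H](O)[C@@H](C)[C@@H]1O[C@@]1(C)C=C
F3 | step 6 | (2S,3R,4R)-4-[(2S,3S)-3-ethenyl-3-methyloxiran-2-yl]pentane-2,3-diol (vinyl oxirane diol) | C[C@H](O)[C@H](O)[C@@H](C)[C@@H]1O[C@@]1(C)C=C
F4 | step 6 | (2R,3S,4R,5R,6S)-2-ethenyl-2,4,6-trimethyloxane-3,5-diol | O[C@@H]1[C@@H](C)[C@H](O)[C@](C)(O[C@H]1C)C=C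
F5 | step 6 | (2S,3S,4R,5R,6S)-3,5-dihydroxy-2,4,6-trimethyloxane-2-carbaldehyde | O[C@@H]1[C@@H](C)[C@H](O)[C@](C)(O[C@H]1C)C=O
F6 | step 6 | tris-TMS ether of 15 | C[Si](C)(C)O[C@@H]1[C@@H](C)[C@H](O[Si](C)(C)C)[C@](C)(O[C@H]1C)[C@@H](O[Si](C)(C)C)[C@@H](C)C(=O)N2[C@@H](Cc3ccccc3)COC2=O
F7 | step 9 | 4-hydroxydec-2-ynoic acid (racemic) | CCCCCCC(O)C#CC(=O)O
F8 | step 9 | 4-oxodec-2-ynoic acid | CCCCCCC(=O)C#CC(=O)O
F9 | step 9 | 7-O-(4-oxodec-2-ynoyl) ester of 16 | CCCCCCC(=O)C#CC(=O)O[C@@H]1[C@@H](C)[C@@H]2OC(=O)[C@H](C)[C@H](O)[C@@]2(C)O[C@H]1C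
F10 | step 9 | 3-O-acetyl-7-O-(4-oxodec-2-ynoyl) core | CCCCCCC(=O)C#CC(=O)O[C@@H]1[C@@H](C)[C@@H]2OC(=O)[C@H](C)[C@H](OC(C)=O)[C@@]2(C)O[C@H]1C
F11 | step 5 | O-TMS ether of the methacrolein adduct | C=C(C)[C@@H](O[Si](C)(C)C)[C@@H](C)C(=O)N1[C@@H](Cc2ccccc2)COC1=O
F12 | step 5 | (4S)-4-benzyl-3-[(2R,3S)-3-hydroxy-2,4-dimethylpent-4-enoyl]-1,3-oxazolidin-2-one | C=C(C)[C@@H](O)[C@@H](C)C(=O)N1[C@@H](Cc2ccccc2)COC1=O
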